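(The runs were generated by integration with made-up constants, and the scatter is random.)

Grey was the flask I had to decide about: was its cool start worth keeping, or would the hot stretch wipe it out, and would staying cool, as amber does, pay better?

| flask | substrate | coupling partner | temperature | remark | time |
|---|---|---|---|---|---|
| cedar | 2 M | 1.2 M | 88 °C | run made earlier |  |
| alder | 2 M | 2.7 M | 104 °C | run made earlier |  |
| ochre | 2.0 M | 1.80 M | 110 °C |  | 6.0 min |
| grey | 2.0 M | 1.80 M |  | at 80 °C until 80 s, from then on at 110 °C | 6.0 min |
| amber | 2.0 M | 1.80 M | 80 °C |  | 6.0 min |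

| run | time / min | target / % | isomer of the product / % |
|---|---|---|---|
| cedar | 1.33 | 16.4 | 1.6 |
| cedar | 2.50 | 23.9 | 4.3 |
| cedar | 4.00 | 29.0 | 8.4 |
| cedar | 6.00 | 30.6 | 14.1 |
| cedar | 12.0 | 28.0 | 26.5 |
| cedar | 20.0 | 26.0 | 32.2 |
| alder | 0.500 | 33.4 | 4.9 |
| alder | 0.833 | 43.4 | 9.7 |
| alder | 1.33 | 49.1 | 17.0 |
| alder | 2.00 | 52.7 | 24.9 |
| alder | 4.00 | 55.6 | 35.4 |
| alder | 6.00 | 57.1 | 38.2 |

(readings scatter by 0.3 percentage points)

- the flask with the highest share of target in all that became target or isomer of the product ("all alike" if they lie within 1.5 percentage points) (ochre / grey / amber / all alike)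
- share of target in all that became target or isomer of the product, ochre
- share of target in all that became target or isomer of the product, grey
- share of target in all that became target or isomer of the product, amber



In both runs target came first and isomer followed, so I read the two as a first-order pair, target ⇌ isomer. Late in alder the ratio of isomer to target moved from 0.637 to 0.669, and I took that last reading as an estimate of its equilibrium constant K. Cedar ended at 1.24, still climbing from 0.946, so that reading is a lower limit for cedar's K, and I used it as it stood. The forward constant is the isomer gained per minute, as a fraction of the charge, divided by the mean of (target − isomer/K) over one early interval: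

k = 0.559 min⁻¹ (alder), 0.128 min⁻¹ (cedar)

I ran ln k and ln K straight along temperature to 110 °C, which gave k = 0.970 min⁻¹ and K = 0.531. From these came what I carried: the relaxation rate λ, forward plus back constant, the pace at which a target–isomer mixture forgets its share:

λ = k(1 + 1/K) = 2.80 min⁻¹; equilibrium share s = 1/(1 + K) = 65.3%

Then I solved both ends, with x = λ × time. Product made all at the start has share s + (1 − s)e^(−x); product made steadily has s + (1 − s)(1 − e^(−x))/x. I expected each flask to fall between the two.

Ochre: x = 16.8, from 65.3% to 67.4%

Grey, counted from the change: x = 13.1, from 65.3% to 68.0%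

Amber, with the same line run down to 80 °C: K = 1.69, λ = 0.0979 min⁻¹, x = 0.587, from 72.1% to 84.7%

Grey's x stood far above one, which is thermodynamic control, and amber's below one, which is kinetic control. The tops for grey and ochre differed by 0.60 percentage points, less than the margin. So I would drop the cool start and expect amber highest.

The forecast named amber, with ochre 65.2%, grey 65.3% and amber 81%, calling amber “kinetically held”; it gives single figures where I keep ranges.

The flasks gave amber as highest, with ochre 65.4%, grey 65.6% and amber 82.6%.

    substrate + coupling partner ⇌ adduct (K = 0.220 M⁻¹, k = 0.00200 M⁻¹ s⁻¹, Ea = 79.0 kJ mol⁻¹, ΔH = −43.0 kJ mol⁻¹)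
    adduct → target (k = 0.0390 s⁻¹, Ea = 96.0 kJ mol⁻¹)
    target ⇌ isomer of the product (K = 2.20, k = 9.90 × 10⁻⁴ s⁻¹, Ea = 103 kJ mol⁻¹, ΔH = −53.0 kJ mol⁻¹)
    (constants at 80 °C)

Grey's 65.6% stands inside my range of 65.3% to 68.0%, after a hot stretch that my estimated λ put at 13.1 relaxation times. The neighbouring flask is grey itself, read at 2.5 min, when the hot stretch had lasted 1.17 min. The same λ gives x = 3.26, so the range runs from 66.6% to 75.5%. At that moment 40% of the substrate was still unbound, and the share of target stood at 70.9%.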